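**Strategy**

Everything rests on cutting the pyran ring (ring C, chroman numbering) at C4–C3 and O1–C8a, a [3+3] union of a ring A 1,3-dielectrophile (benzylic bromide at C4, aryl iodide at C8a) with the enolate of a ring B arylacetaldehyde (C3–C2–O1 as a C,O-dinucleophile). One copper-catalysed domino C-benzylation/O-arylation joins both halves and closes ring C as a 3-aryl-4H-chromene; it exploits the ortho relationship of C4a and C8a on ring A and the acidity of C3 next to ring B. Iridium-catalysed asymmetric hydrogenation then sets C3 as S. Desilylation, hydrogenolysis and aerobic oxidation release the C6 phenol and the ring B quinone from its dibenzyl hydroquinone.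

Key step: step 8

Remark: atoms are numbered as in the chroman skeleton (O1, C2, C3, C4, C4a, C5–C8, C8a); ring A is the benzo ring, ring B the quinone ring, ring C the pyran ring.
Remark: compounds 1, 6 and 7 are taken as catalogue chemicals.
Remark: in step 9 the ligand antipode that delivers (3S) is used; which antipode that is has to be fixed in a small screen of both, since the sense of induction cannot be assigned safely by analogy.

**Route**

Step 1
Reactants: 1 3-hydroxy-4,5-dimethoxybenzaldehyde
Product: 2 3,4-dimethoxy-5-[(triisopropylsilyl)oxy]benzaldehyde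
Conditions: TIPSCl, imidazole, DMF, rt
Reagents that add atoms: triisopropylsilyl chloride, CC(C)[Si](Cl)(C(C)C)C(C)C
Why: Imidazole-promoted O-silylation of the only phenol installs a bulky, base-tolerant triisopropylsilyl ether that later shields the neighbouring ring CH.

Step 2
Reactants: 2 3,4-dimethoxy-5-[(triisopropylsilyl)oxy]benzaldehyde
Product: 3 2-iodo-3,4-dimethoxy-5-[(triisopropylsilyl)oxy]benzaldehyde
Conditions: I2, CF3CO2Ag, CH2Cl2, 0 °C to rt
Reagents that add atoms: iodine, II
Why: Silver-assisted electrophilic aromatic iodination should take the CH flanked by CHO and OMe (para to the silyloxy group), because the other activated CH lies between CHO and the bulky OSi(iPr)3 group.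

Step 3
Reactants: 3 2-iodo-3,4-dimethoxy-5-[(triisopropylsilyl)oxy]benzaldehyde
Product: 4 {2-iodo-3,4-dimethoxy-5-[(triisopropylsilyl)oxy]phenyl}methanol
Conditions: NaBH4, THF/MeOH, 0 °C
Reagents that add atoms: none
Why: Chemoselective borohydride reduction of the aldehyde leaves the aryl iodide and the aryl silyl ether untouched.

Step 4
Reactants: 4 {2-iodo-3,4-dimethoxy-5-[(triisopropylsilyl)oxy]phenyl}methanol
Product: 5 2-iodo-3,4-dimethoxy-5-[(triisopropylsilyl)oxy]benzyl bromide
Conditions: CBr4, PPh3, CH2Cl2, 0 °C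
Reagents that add atoms: tetrabromomethane, BrC(Br)(Br)Br
Why: The Appel reaction converts the benzylic alcohol into the bromide under neutral conditions that spare the silyl ether.

Step 5
Reactants: 6 2,3-dimethoxy-1,4-benzoquinone; 7 allyltributylstannane
Product: 8 5-allyl-2,3-dimethoxybenzene-1,4-diol
Conditions: BF3·OEt2, CH2Cl2, −78 °C; aq. Na2S2O4 work-up
Reagents that add atoms: none
Why: Lewis acid-promoted conjugate allylation of a quinone by an allylstannane (a Hosomi–Sakurai-type reaction) at an unsubstituted ring carbon, followed by tautomerisation, should give the allyl hydroquinone.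

Step 6
Reactants: 8 5-allyl-2,3-dimethoxybenzene-1,4-diol
Product: 9 1-allyl-2,5-bis(benzyloxy)-3,4-dimethoxybenzene
Conditions: BnBr, K2CO3, DMF, rt, under argon
Reagents that add atoms: benzyl bromide, BrCc1ccccc1
Why: Williamson etherification of both phenols with exclusion of air masks the hydroquinone as hydrogenolysable benzyl ethers.

Step 7
Reactants: 9 1-allyl-2,5-bis(benzyloxy)-3,4-dimethoxybenzene
Product: 11 2-[2,5-bis(benzyloxy)-3,4-dimethoxyphenyl]acetaldehyde, via vicinal diol 10 (not isolated)
Conditions: OsO4 (2 mol%), NaIO4, 2,6-lutidine, dioxane/H2O, rt; used crude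
Reagents that add atoms: osmium tetroxide, O=[Os](=O)(=O)=O (catalytic, re-formed by periodate); sodium periodate, [Na+].[O-]I(=O)(=O)=O
Why: The Lemieux–Johnson oxidation (catalytic dihydroxylation, then periodate glycol cleavage) should cut the terminal alkene to the arylacetaldehyde without attacking the electron-rich arene.

Step 8
Reactants: 5 2-iodo-3,4-dimethoxy-5-[(triisopropylsilyl)oxy]benzyl bromide; 11 2-[2,5-bis(benzyloxy)-3,4-dimethoxyphenyl]acetaldehyde
Product: 13 3-[2,5-bis(benzyloxy)-3,4-dimethoxyphenyl]-7,8-dimethoxy-6-[(triisopropylsilyl)oxy]-4H-chromene, via C-benzylated aldehyde 12 (not isolated)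
Conditions: Cs2CO3, CuI (10 mol%), 1,10-phenanthroline (20 mol%), degassed MeCN, 5 added slowly at rt, then 80 °C
Reagents that add atoms: none
Why: Proposed new method: Cs2CO3 generates the aryl-conjugated enolate of 11, whose carbon C3 displaces the benzylic bromide of 5 in an SN2 step (C4–C3) to give 12, and the re-formed enolate of 12 is then O-arylated at C8a under CuI/phenanthroline catalysis (O1–C8a) through a monovalent copper enolate, oxidative addition of the C8a–I bond to trivalent copper and C–O reductive elimination. The closest known reaction type is the copper-catalysed domino C-benzylation/O-arylation of 1,3-dicarbonyl compounds with 2-halobenzyl halides that gives 4H-chromenes, together with copper-catalysed intramolecular O-arylation of ketone enolates; what is new is a simple alpha-aryl aldehyde as the C,O-dinucleophile. Ring C closes in a 6-exo fashion by attack of the enolate oxygen on C8a via a seven-membered cupracycle, the only closure open to the enolate because C-arylation would need a four-membered ring. No stereocentre leaves the step: C3 of 12 is racemic and becomes sp2 in 13, and its configuration is set in step 9. The step needs C- over O-benzylation, mono- over dialkylation and ring closure over aldol self-condensation; the soft aryl-stabilised enolate and a benzylic bromide favour attack through carbon, the ortho-benzyloxy group of ring B and the slow addition of 5 before heating hold back the second alkylation and the aldol pathway, and the iodide sits three atoms from C4 so that only the six-membered ether can form.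

Step 9
Reactants: 13 3-[2,5-bis(benzyloxy)-3,4-dimethoxyphenyl]-7,8-dimethoxy-6-[(triisopropylsilyl)oxy]-4H-chromene
Product: 14 (3S)-3-[2,5-bis(benzyloxy)-3,4-dimethoxyphenyl]-7,8-dimethoxy-6-[(triisopropylsilyl)oxy]chromane
Conditions: H2 (50 bar), [Ir(cod)(L*)][B(3,5-(CF3)2C6H3)4] (1 mol%, L* = 4-tert-butyl-2-[2-(diphenylphosphino)phenyl]-4,5-dihydrooxazole, one antipode), CH2Cl2, rt
Reagents that add atoms: none
Why: Iridium-catalysed asymmetric hydrogenation of a trisubstituted cyclic enol ether with a chiral P,N ligand, a reaction established for 4H-chromenes, should add H2 to one face of C2=C3 under catalyst control and so set C3 as S, while benzyl ethers and the silyl ether stay intact.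

Step 10
Reactants: 14 (3S)-3-[2,5-bis(benzyloxy)-3,4-dimethoxyphenyl]-7,8-dimethoxy-6-[(triisopropylsilyl)oxy]chromane
Product: 15 (3S)-3-[2,5-bis(benzyloxy)-3,4-dimethoxyphenyl]-7,8-dimethoxychroman-6-ol
Conditions: Bu4NF, AcOH, THF, 0 °C
Reagents that add atoms: none
Why: Fluoride-induced cleavage of the aryl silyl ether, buffered with acetic acid, frees the C6 phenol before the base-sensitive quinone exists.

Step 11
Reactants: 15 (3S)-3-[2,5-bis(benzyloxy)-3,4-dimethoxyphenyl]-7,8-dimethoxychroman-6-ol
Product: 17 5-[(3S)-6-hydroxy-7,8-dimethoxy-3,4-dihydro-2H-chromen-3-yl]-2,3-dimethoxycyclohexa-2,5-diene-1,4-dione, via hydroquinone 16 (not isolated)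
Conditions: H2 (1 atm), Pd/C, EtOAc, rt; filter; then air, rt
Reagents that add atoms: none
Why: Hydrogenolysis of the two benzyl ethers frees the ring B hydroquinone, which should autoxidise to the quinone in air while the ring A para-alkoxyphenol, of much higher oxidation potential, stays intact, and the neutral medium avoids epimerisation of C3 through a quinone methide tautomer.

**Compound list**

1 | 3-hydroxy-4,5-dimethoxybenzaldehyde | COc1cc(C=O)cc(O)c1OC | starting material
2 | 3,4-dimethoxy-5-[(triisopropylsilyl)oxy]benzaldehyde | COc1cc(C=O)cc(O[Si](C(C)C)(C(C)C)C(C)C)c1OC | intermediate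
3 | 2-iodo-3,4-dimethoxy-5-[(triisopropylsilyl)oxy]benzaldehyde | COc1c(I)c(C=O)cc(O[Si](C(C)C)(C(C)C)C(C)C)c1OC | intermediate
4 | {2-iodo-3,4-dimethoxy-5-[(triisopropylsilyl)oxy]phenyl}methanol | COc1c(I)c(CO)cc(O[Si](C(C)C)(C(C)C)C(C)C)c1OC | intermediate
5 | 2-iodo-3,4-dimethoxy-5-[(triisopropylsilyl)oxy]benzyl bromide (fragment A) | COc1c(I)c(CBr)cc(O[Si](C(C)C)(C(C)C)C(C)C)c1OC | intermediate
6 | 2,3-dimethoxy-1,4-benzoquinone | COC1=C(OC)C(=O)C=CC1=O | starting material
7 | allyltributylstannane | C=CC[Sn](CCCC)(CCCC)CCCC | starting material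
8 | 5-allyl-2,3-dimethoxybenzene-1,4-diol | COc1c(O)cc(CC=C)c(O)c1OC | intermediate
9 | 1-allyl-2,5-bis(benzyloxy)-3,4-dimethoxybenzene | COc1c(OCc2ccccc2)cc(CC=C)c(OCc2ccccc2)c1OC | intermediate
10 | 3-[2,5-bis(benzyloxy)-3,4-dimethoxyphenyl]propane-1,2-diol (racemic) | COc1c(OCc2ccccc2)cc(CC(O)CO)c(OCc2ccccc2)c1OC | intermediate
11 | 2-[2,5-bis(benzyloxy)-3,4-dimethoxyphenyl]acetaldehyde (fragment B) | COc1c(OCc2ccccc2)cc(CC=O)c(OCc2ccccc2)c1OC | intermediate
12 | 2-[2,5-bis(benzyloxy)-3,4-dimethoxyphenyl]-3-{2-iodo-3,4-dimethoxy-5-[(triisopropylsilyl)oxy]phenyl}propanal (racemic) | COc1c(OCc2ccccc2)cc(C(C=O)Cc2cc(O[Si](C(C)C)(C(C)C)C(C)C)c(OC)c(OC)c2I)c(OCc2ccccc2)c1OC | intermediate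
13 | 3-[2,5-bis(benzyloxy)-3,4-dimethoxyphenyl]-7,8-dimethoxy-6-[(triisopropylsilyl)oxy]-4H-chromene | COc1c(OCc2ccccc2)cc(C2=COc3c(cc(O[Si](C(C)C)(C(C)C)C(C)C)c(OC)c3OC)C2)c(OCc2ccccc2)c1OC | intermediate
14 | (3S)-3-[2,5-bis(benzyloxy)-3,4-dimethoxyphenyl]-7,8-dimethoxy-6-[(triisopropylsilyl)oxy]chromane | COc1c(OCc2ccccc2)cc([C@H]2COc3c(cc(O[Si](C(C)C)(C(C)C)C(C)C)c(OC)c3OC)C2)c(OCc2ccccc2)c1OC | intermediate
15 | (3S)-3-[2,5-bis(benzyloxy)-3,4-dimethoxyphenyl]-7,8-dimethoxychroman-6-ol | COc1c(OCc2ccccc2)cc([C@H]2COc3c(cc(O)c(OC)c3OC)C2)c(OCc2ccccc2)c1OC | intermediate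
16 | (3S)-3-(2,5-dihydroxy-3,4-dimethoxyphenyl)-7,8-dimethoxychroman-6-ol | COc1c(O)cc([C@H]2COc3c(cc(O)c(OC)c3OC)C2)c(O)c1OC | intermediate
17 | 5-[(3S)-6-hydroxy-7,8-dimethoxy-3,4-dihydro-2H-chromen-3-yl]-2,3-dimethoxycyclohexa-2,5-diene-1,4-dione | COC1=C(OC)C(=O)C([C@H]2COc3c(cc(O)c(OC)c3OC)C2)=CC1=O | target

**Step count and risks**

Total step count: 11. Longest linear sequence: 8 steps (steps 1, 2, 3, 4, 8, 9, 10, 11); the ring B branch (steps 5, 6, 7) joins at step 8.

Steps most likely to fail:

Step 8 (Proposed new method). The enolate chemistry may divert into aldol self-condensation, O-benzylation or a second C-benzylation. The copper cycle may also stall at the hindered, electron-rich aryl iodide, so that the sequence stops at the open-chain aldehyde, or the base may strip the silyl ether. A fallback of known reactions sets out from 11 and 5 and comes back at 14. Pinnick oxidation of 11 (NaClO2, NaH2PO4, 2-methyl-2-butene, t-BuOH/H2O) gives the arylacetic acid F1. Its mixed pivalic anhydride (PivCl, Et3N, then LiCl) acylates (4S)-4-benzyl-1,3-oxazolidin-2-one to the N-acyl oxazolidinone F2. Evans alkylation of the sodium Z-enolate (NaN(SiMe3)2, THF, −78 °C) with 5, on the face away from the benzyl group, forms C4–C3 and should give the (2S)-alkylated imide F3. LiBH4 (THF, MeOH, 0 °C) removes the auxiliary to give the (2S)-primary alcohol F4. Ullmann-type intramolecular etherification (CuI, 1,10-phenanthroline, Cs2CO3, toluene, 110 °C) forms O1–C8a and delivers 14, so that step 9 is not needed.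

Step 9. Facial selectivity may be poor on an enol ether carrying an ortho-substituted aryl group, and the acidic iridium hydrides may protonate the enol ether so that it isomerises or is reduced without control. A fallback sets out from 13 and comes back at 14. A ruthenium hydride (RuHCl(CO)(PPh3)3, toluene, 80 °C) moves the double bond into conjugation with ring A to give the 3-aryl-2H-chromene F5. This stilbene-like trisubstituted alkene belongs to the isoflav-3-ene class, for which iridium P,N catalysts are established, and its asymmetric hydrogenation should give 14.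

Step 2. Iodination may go in part to the CH next to the silyloxy group, or the acid set free may cause protodesilylation. A fallback sets out from 2 and comes back at 4. NaBH4 reduction gives the benzylic alcohol F6. Directed ortho-lithiation (n-BuLi, 2.2 equiv, TMEDA, Et2O, 0 °C) should take the CH between the lithium alkoxide arm and the methoxy group, which cooperate, whereas the bulky silyloxy group does not coordinate. Quenching with I2 gives 4.

**Further compounds**

F1 | step 8 | 2-[2,5-bis(benzyloxy)-3,4-dimethoxyphenyl]acetic acid | OC(=O)Cc1cc(OCc2ccccc2)c(OC)c(OC)c1OCc1ccccc1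
F2 | step 8 | (4S)-4-benzyl-3-{[2,5-bis(benzyloxy)-3,4-dimethoxyphenyl]acetyl}-1,3-oxazolidin-2-one | O=C1OC[C@H](Cc2ccccc2)N1C(=O)Cc1cc(OCc2ccccc2)c(OC)c(OC)c1OCc1ccccc1
F3 | step 8 | (4S)-4-benzyl-3-[(2S)-2-[2,5-bis(benzyloxy)-3,4-dimethoxyphenyl]-3-{2-iodo-3,4-dimethoxy-5-[(triisopropylsilyl)oxy]phenyl}propanoyl]-1,3-oxazolidin-2-one | O=C1OC[C@H](Cc2ccccc2)N1C(=O)[C@@H](Cc1cc(O[Si](C(C)C)(C(C)C)C(C)C)c(OC)c(OC)c1I)c1cc(OCc2ccccc2)c(OC)c(OC)c1OCc1ccccc1
F4 | step 8 | (2S)-2-[2,5-bis(benzyloxy)-3,4-dimethoxyphenyl]-3-{2-iodo-3,4-dimethoxy-5-[(triisopropylsilyl)oxy]phenyl}propan-1-ol | OC[C@@H](Cc1cc(O[Si](C(C)C)(C(C)C)C(C)C)c(OC)c(OC)c1I)c1cc(OCc2ccccc2)c(OC)c(OC)c1OCc1ccccc1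
F5 | step 9 | 3-[2,5-bis(benzyloxy)-3,4-dimethoxyphenyl]-7,8-dimethoxy-6-[(triisopropylsilyl)oxy]-2H-chromene | COc1c(OCc2ccccc2)cc(C2=Cc3cc(O[Si](C(C)C)(C(C)C)C(C)C)c(OC)c(OC)c3OC2)c(OCc2ccccc2)c1OC
F6 | step 2 | {3,4-dimethoxy-5-[(triisopropylsilyl)oxy]phenyl}methanol | COc1cc(CO)cc(O[Si](C(C)C)(C(C)C)C(C)C)c1OC
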